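Amounts come first: west holds less X, the solid substrate, than L, the reagent, while south holds more. The lesser charge (the limiting reagent) is therefore X in west and L in south.

| flask | X | L | temperature | remark | time |
|---|---|---|---|---|---|
| west | 0.54 M | 0.80 M | 19 °C | run made earlier |  |
| south | 1.2 M | 0.80 M | 60 °C | run made earlier |  |
| dusk | 0.80 M | 0.800 M | 50 °C |  | 3.0 d |
| autumn | 0.80 M | 0.800 M | 25 °C |  | 3.0 d |
| dawn | 0.80 M | 0.800 M | 75 °C |  | 3.0 d |
| noon | 0.80 M | 0.800 M | 0 °C |  | 3.0 d |

west run (percent of the X charged): time / d: D / % = 2.08: 7.2; 4.00: 9.8; 6.00: 11.0; 8.00: 11.1; 10.0: 12.0; 12.0: 11.8; 15.0: 12.8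

south run (percent of the X charged): time / h: D / % = 4.00: 3.3; 5.00: 5.5; 8.00: 7.6; 12.0: 11.2; 20.0: 19.5; 30.0: 28.5; 40.0: 32.1

(scatter of a reading: 0.5 percentage points)

- as a solid, counted per litre of solution: X
- at the start none of X is in solution
- what has only dissolved of X counts as not reacted

- the best flask by amount of D, in percent of the X charged; "all alike" if 1.5 percentage points covers them all (dusk / autumn / dawn / noon / all alike)
- amount of D at the end, in percent of the X charged, dusk
- amount of D at the end, in percent of the X charged, autumn
- amount of D at the end, in percent of the X charged, dawn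
- amount of D at the end, in percent of the X charged, noon

The reading taken here is that a flask stops climbing once its lesser charge has reacted, with the product D taking one share of it. West's last reading gives 12.8% of its X. South's last reading, still rising, gives 48.1% of its L so far. This number, the D formed per unit of the lesser charge that has reacted, is the split S; south's value counts its whole L as reacted, and in these two readings the split appears to grow with temperature.

The four new flasks hold X and L equal, so D in percent of X is S itself once they finish. Autumn looks nearly the same as west, with the same L, but with 0.80 M of X against 0.54 M and 25 °C against 19 °C. West stood at 9.8% after 4.00 d, so autumn should stand near that after 3.0 d, a little short of its end close to 12.8%. Noon, colder than west, should lie far below 12.8% at that time. Dusk should lie below 48.1% and dawn above it, so this reckoning names dawn.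

The forecast reads the same plateau differently, “so I read it as an equilibrium”. It gives 36% for dusk, 10% for autumn, 69% for dawn and 1.7% for noon, and it also names dawn.

The flasks give 31.0% for dusk, 9.82% for autumn, 72.2% for dawn and 1.17% for noon, so dawn is best.

    Z ⇌ Q (K = 7.40, k = 61.0 /h, Ea = 74.0 kJ/mol, ΔH = −73.0 kJ/mol)
    E ⇌ Z (K = 0.00890, k = 0.0500 /h, Ea = 93.0 kJ/mol, ΔH = 6.00 kJ/mol)
    L + Q → G (k = 31.0 /M/h, Ea = 62.0 kJ/mol)
    X ⇌ E, rate k4*(cs4 - [E]) while solid is left; crystals form when [E] > cs4 (solubility = 0.600 M, k = 0.0450 /h)
    L + Z → D (k = 11.0 /M/h, Ea = 58.0 kJ/mol)
    (constants at 25 °C)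

With 0.52% of its L left, dawn's split of 72.2% stands above south's reading of 48.1%. The main reason for dawn's split is the backward run from Q to Z, two species formed on the way: without it, dawn's D falls from 72.2% to 2.75%. A flask like noon kept at 25 °C holds D 9.82% against G, the other product, 75.9%, so its split of what has reacted is 11.5%, against 12.8% in west's last reading.

The data come from a simulation for substances that don't exist, and the scatter is random.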